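## Retrosynthetic overview

1. The target is a trans-(2S,3S)-2,3-diaryl-2,3-dihydrobenzofuran: ring A is the benzo ring, ring B the resorcinol ring on C3, ring C the catechol ring on C2, ring D the resorcinol ring of the C5 styryl arm. The strategy rests on the 4-OH of ring C being para to C2: a C2=C3 alkene is then the tautomer of a ring C para-quinone methide carrying H on C3, and O1 of ring A is placed to close a five-membered ring on C2.
2. Last disconnections: the five O–CH3 bonds (BBr3), then the C5–vinyl bond (Mizoroki–Heck coupling of a C5 bromide with 3,5-dimethoxystyrene).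
3. Key disconnection: C3–H and O1–C2, back to an acyclic 1,1,2-triarylethene with the ring A phenol and the ring C 4-OH free.
4. The triarylethene comes from a 2-hydroxybenzophenone (rings A and B; 5-bromosalicylaldehyde plus aryl Grignard reagent, then MnO2) and a ring C benzyl Grignard reagent made from O-silylated vanillin, by addition, dehydration and desilylation.
5. Ring order: rings A to D are bought as arenes; the dihydrofuran ring is the only ring made, in step 9.

Key step: step 9

Assumption: step 7 should give the triarylethene as an E/Z mixture; both isomers lead to the same quinone methide 14, so the mixture is carried on and the E isomer is drawn for 12 and 13.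

## Route

Step 1
Reactants: 1 5-bromosalicylaldehyde (5-bromo-2-hydroxybenzaldehyde); 2 1-bromo-3,5-dimethoxybenzene
Product: 4 4-bromo-2-[(3,5-dimethoxyphenyl)(hydroxy)methyl]phenol (racemic), via 3,5-dimethoxyphenylmagnesium bromide 3 (not isolated)
Conditions: 2 (2.3 equiv), Mg, THF, 40 °C; then 1, THF, 0 °C → rt; aq. NH4Cl
Reagents that add atoms: none
Why: Grignard addition to an aldehyde, in which the first equivalent of 3 deprotonates the phenol and the second adds to the formyl group of the magnesium phenoxide; the ring A bromide does not exchange with an arylmagnesium bromide at this temperature, and the carbinol centre forms as the racemate and is removed in step 2.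

Step 2
Reactants: 4 4-bromo-2-[(3,5-dimethoxyphenyl)(hydroxy)methyl]phenol
Product: 5 (5-bromo-2-hydroxyphenyl)(3,5-dimethoxyphenyl)methanone
Conditions: MnO2 (10 equiv), CH2Cl2, rt
Reagents that add atoms: none
Why: MnO2 oxidation of a doubly benzylic secondary alcohol to the diaryl ketone, which should leave the phenol and the aryl bromide untouched.

Step 3
Reactants: 6 vanillin (4-hydroxy-3-methoxybenzaldehyde)
Product: 7 4-(tert-butyldimethylsilyloxy)-3-methoxybenzaldehyde
Conditions: TBSCl, imidazole, CH2Cl2, rt
Reagents that add atoms: tert-butyldimethylsilyl chloride, CC(C)(C)[Si](C)(C)Cl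
Why: Silylation of a phenol, which masks the acidic 4-OH so that a benzylic organomagnesium reagent can later be made from this ring.

Step 4
Reactants: 7 4-(tert-butyldimethylsilyloxy)-3-methoxybenzaldehyde
Product: 8 [4-(tert-butyldimethylsilyloxy)-3-methoxyphenyl]methanol
Conditions: NaBH4, MeOH, 0 °C
Reagents that add atoms: none
Why: Hydride reduction of an aryl aldehyde, which is fast enough at 0 °C that the aryl silyl ether should survive the methanolic medium.

Step 5
Reactants: 8 [4-(tert-butyldimethylsilyloxy)-3-methoxyphenyl]methanol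
Product: 9 tert-butyl[4-(chloromethyl)-2-methoxyphenoxy]dimethylsilane
Conditions: SOCl2, Et3N, CH2Cl2, 0 °C; used directly
Reagents that add atoms: thionyl chloride, ClS(Cl)=O
Why: Chlorination of an electron-rich benzylic alcohol through its chlorosulfite, with the amine taking up HCl so that the silyl ether is spared.

Step 6
Reactants: 9 tert-butyl[4-(chloromethyl)-2-methoxyphenoxy]dimethylsilane; 5 (5-bromo-2-hydroxyphenyl)(3,5-dimethoxyphenyl)methanone
Product: 11 4-bromo-2-{2-[4-(tert-butyldimethylsilyloxy)-3-methoxyphenyl]-1-(3,5-dimethoxyphenyl)-1-hydroxyethyl}phenol (racemic), via 4-(tert-butyldimethylsilyloxy)-3-methoxybenzylmagnesium chloride 10 (not isolated)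
Conditions: 9 (3 equiv, slow addition), Mg, THF, 0 °C; then 5, THF, 0 °C → rt; aq. NH4Cl
Reagents that add atoms: none
Why: Benzyl Grignard addition to a non-enolisable diaryl ketone, in which the first equivalent forms the chelated magnesium phenoxide and a further equivalent adds to the carbonyl group; slow addition of the chloride at high dilution should hold back Wurtz coupling, and the tertiary carbinol centre forms as the racemate and is removed in step 7.

Step 7
Reactants: 11 4-bromo-2-{2-[4-(tert-butyldimethylsilyloxy)-3-methoxyphenyl]-1-(3,5-dimethoxyphenyl)-1-hydroxyethyl}phenol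
Product: 12 4-bromo-2-{(E)-2-[4-(tert-butyldimethylsilyloxy)-3-methoxyphenyl]-1-(3,5-dimethoxyphenyl)ethenyl}phenol
Conditions: p-TsOH·H2O (2 mol %), MgSO4, toluene, rt; stopped at full conversion
Reagents that add atoms: none
Why: E1 dehydration of a tertiary bis-benzylic alcohol through the cation that the ortho-hydroxyl of ring A stabilises, with only the CH2 hydrogens available so that the C2=C3 alkene is the sole regiochemical outcome; the silyl group on the ring C oxygen keeps the quinone methide path closed, and any cyclised by-product, which would be racemic, is removed by chromatography.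

Step 8
Reactants: 12 4-bromo-2-{(E)-2-[4-(tert-butyldimethylsilyloxy)-3-methoxyphenyl]-1-(3,5-dimethoxyphenyl)ethenyl}phenol
Product: 13 4-bromo-2-[(E)-1-(3,5-dimethoxyphenyl)-2-(4-hydroxy-3-methoxyphenyl)ethenyl]phenol
Conditions: n-Bu4NF, AcOH, THF, 0 °C
Reagents that add atoms: none
Why: Fluoride cleavage of an aryl silyl ether under buffered conditions, so that the 4-hydroxystilbene is released without any acid strong enough to cyclise it.

Step 9
Reactants: 13 4-bromo-2-[(E)-1-(3,5-dimethoxyphenyl)-2-(4-hydroxy-3-methoxyphenyl)ethenyl]phenol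
Product: 15 4-[(2S,3S)-5-bromo-3-(3,5-dimethoxyphenyl)-2,3-dihydro-1-benzofuran-2-yl]-2-methoxyphenol, via para-quinone methide 14 (not isolated)
Conditions: 3,3'-bis(2,4,6-triisopropylphenyl)-1,1'-binaphthyl-2,2'-diyl hydrogen phosphate [TRIP] (10 mol %; the antipode that gives the (2S,3S) product), toluene (0.02 M), rt
Reagents that add atoms: none
Why: Proposed new method: the phosphoric acid is anchored by a hydrogen bond from the ring A hydroxyl, which lies next to C3, and transfers its proton to one face of C3 while the para-hydroxyl of ring C gives up its own proton, so the C2=C3 stilbene passes into para-quinone methide 14 (or its phosphate ion pair) with the C3–H stereocentre in place; no oxidant is involved because alkene and product are isomers. The phosphate, still bound to the ring A hydroxyl, then serves as general base while this oxygen adds to the methide carbon C2 in an oxa-1,6-addition that restores the aromaticity of ring C and closes the dihydrofuran ring in the 5-exo-trig mode. C3 is under catalyst control (enantioselective protonation inside the 2,4,6-triisopropylphenyl pocket), and C2 is under substrate control, since O1 approaches C2 anti to the ring B aryl group on C3 and, the addition being reversible through 14 with C3 untouched, C2 also settles thermodynamically in the trans arrangement. The closest known reaction types are chiral phosphoric acid-catalysed additions to quinone methides generated in situ from hydroxystyrenes and the achiral acid-catalysed cyclisation of 2-hydroxystilbenes to 2-aryl-2,3-dihydrobenzofurans. The step needs protonation at C3, not at C2, to be the productive event, which the substrate secures because C2-protonation gives an ortho-quinone methide of ring A with no nucleophile within reach that can only return to the alkene (both alkene isomers therefore funnel into 14), while the bromine blocks the para position of the ring A phenol against C-alkylation. The enantiomer of the acid that delivers (2S,3S)-15 would be fixed in a first screen.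

Step 10
Reactants: 15 4-[(2S,3S)-5-bromo-3-(3,5-dimethoxyphenyl)-2,3-dihydro-1-benzofuran-2-yl]-2-methoxyphenol; 16 3,5-dimethoxystyrene
Product: 17 4-[(2S,3S)-3-(3,5-dimethoxyphenyl)-5-[(E)-2-(3,5-dimethoxyphenyl)ethenyl]-2,3-dihydro-1-benzofuran-2-yl]-2-methoxyphenol
Conditions: 16 (1.5 equiv), Pd(OAc)2 (5 mol %), P(t-Bu)3·HBF4 (10 mol %), Cy2NMe, 1,4-dioxane, 80 °C
Reagents that add atoms: none
Why: Mizoroki–Heck coupling, in which oxidative addition of the electron-rich C5 bromide to zerovalent palladium is helped by the bulky trialkylphosphine and syn-insertion followed by syn-β-hydride elimination gives the E-stilbene; the hindered amine in a non-polar solvent should not form enough ring C phenoxide to open the C2–O1 bond, so both stereocentres are left alone.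

Step 11
Reactants: 17 4-[(2S,3S)-3-(3,5-dimethoxyphenyl)-5-[(E)-2-(3,5-dimethoxyphenyl)ethenyl]-2,3-dihydro-1-benzofuran-2-yl]-2-methoxyphenol
Product: 18 4-[(2S,3S)-3-(3,5-dihydroxyphenyl)-5-[(E)-2-(3,5-dihydroxyphenyl)ethenyl]-2,3-dihydro-1-benzofuran-2-yl]benzene-1,2-diol (target)
Conditions: BBr3 (12 equiv), CH2Cl2, −78 → 0 °C; then ice-water, under argon
Reagents that add atoms: none
Why: Lewis acid cleavage of the five aryl methyl ethers by bromide attack on the methyl groups of the O–BBr2 adducts; the ring C oxygens are tied up early as a catechol borate, a poor donor, which should disfavour ionisation of the benzylic C2–O1 bond, and any opening that does occur re-closes to the same trans ring without touching C3.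

## Compound list

1 | 5-bromosalicylaldehyde | O=Cc1cc(Br)ccc1O | starting material
2 | 1-bromo-3,5-dimethoxybenzene | COc1cc(Br)cc(OC)c1 | starting material
3 | 3,5-dimethoxyphenylmagnesium bromide (formed in the flask) | COc1cc(cc(OC)c1)[Mg]Br | intermediate
4 | 4-bromo-2-[(3,5-dimethoxyphenyl)(hydroxy)methyl]phenol (racemic) | COc1cc(OC)cc(c1)C(O)c1cc(Br)ccc1O | intermediate
5 | (5-bromo-2-hydroxyphenyl)(3,5-dimethoxyphenyl)methanone | COc1cc(OC)cc(c1)C(=O)c1cc(Br)ccc1O | intermediate
6 | vanillin | O=Cc1ccc(O)c(OC)c1 | starting material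
7 | 4-(tert-butyldimethylsilyloxy)-3-methoxybenzaldehyde | COc1cc(C=O)ccc1O[Si](C)(C)C(C)(C)C | intermediate
8 | [4-(tert-butyldimethylsilyloxy)-3-methoxyphenyl]methanol | COc1cc(CO)ccc1O[Si](C)(C)C(C)(C)C | intermediate
9 | tert-butyl[4-(chloromethyl)-2-methoxyphenoxy]dimethylsilane | COc1cc(CCl)ccc1O[Si](C)(C)C(C)(C)C | intermediate
10 | 4-(tert-butyldimethylsilyloxy)-3-methoxybenzylmagnesium chloride (formed in the flask) | COc1cc(C[Mg]Cl)ccc1O[Si](C)(C)C(C)(C)C | intermediate
11 | 4-bromo-2-{2-[4-(tert-butyldimethylsilyloxy)-3-methoxyphenyl]-1-(3,5-dimethoxyphenyl)-1-hydroxyethyl}phenol (racemic) | COc1cc(OC)cc(c1)C(O)(Cc1ccc(O[Si](C)(C)C(C)(C)C)c(OC)c1)c1cc(Br)ccc1O | intermediate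
12 | 4-bromo-2-{(E)-2-[4-(tert-butyldimethylsilyloxy)-3-methoxyphenyl]-1-(3,5-dimethoxyphenyl)ethenyl}phenol (E isomer drawn) | COc1cc(/C=C(\c2cc(OC)cc(OC)c2)c2cc(Br)ccc2O)ccc1O[Si](C)(C)C(C)(C)C | intermediate
13 | 4-bromo-2-[(E)-1-(3,5-dimethoxyphenyl)-2-(4-hydroxy-3-methoxyphenyl)ethenyl]phenol (E isomer drawn) | COc1cc(/C=C(\c2cc(OC)cc(OC)c2)c2cc(Br)ccc2O)ccc1O | intermediate
14 | 4-[(2S)-2-(5-bromo-2-hydroxyphenyl)-2-(3,5-dimethoxyphenyl)ethylidene]-2-methoxycyclohexa-2,5-dien-1-one (formed in the flask; exocyclic alkene geometry not defined) | COC1=CC(=C[C@@H](c2cc(OC)cc(OC)c2)c2cc(Br)ccc2O)C=CC1=O | intermediate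
15 | 4-[(2S,3S)-5-bromo-3-(3,5-dimethoxyphenyl)-2,3-dihydro-1-benzofuran-2-yl]-2-methoxyphenol (trans) | Brc1ccc2c(c1)[C@H](c1cc(OC)cc(OC)c1)[C@@H](c1ccc(O)c(OC)c1)O2 | intermediate
16 | 3,5-dimethoxystyrene | C=Cc1cc(OC)cc(OC)c1 | starting material
17 | 4-[(2S,3S)-3-(3,5-dimethoxyphenyl)-5-[(E)-2-(3,5-dimethoxyphenyl)ethenyl]-2,3-dihydro-1-benzofuran-2-yl]-2-methoxyphenol | COc1cc(OC)cc(/C=C/c2ccc3c(c2)[C@H](c2cc(OC)cc(OC)c2)[C@@H](c2ccc(O)c(OC)c2)O3)c1 | intermediate
18 | 4-[(2S,3S)-3-(3,5-dihydroxyphenyl)-5-[(E)-2-(3,5-dihydroxyphenyl)ethenyl]-2,3-dihydro-1-benzofuran-2-yl]benzene-1,2-diol | Oc1cc(O)cc(/C=C/c2ccc3c(c2)[C@H](c2cc(O)cc(O)c2)[C@@H](c2ccc(O)c(O)c2)O3)c1 | target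

## Step count and risks

Total step count: 11. Longest linear sequence: 9 steps (vanillin 6 to target 18, steps 3 to 11).

**Step 9 (Proposed new method).**
- What may go wrong: proton transfer to C3 may be too slow with an acid of this strength, or may not be face-selective.
- The product may also re-open through 14 and return to the alkene on long exposure, which would erode the configuration at C3.
- The quinone methide may alkylate the electron-rich rings of a second molecule.
- Fallback by known chemistry, setting out from ketone 5 and alcohol 8 and coming back at 15: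
  - Mitsunobu etherification of the phenol of 5 with 8 (PPh3, DIAD, THF) would give (5-bromo-2-{[4-(tert-butyldimethylsilyloxy)-3-methoxyphenyl]methoxy}phenyl)(3,5-dimethoxyphenyl)methanone F1.
  - Condensation with hydrazine (N2H4, cat. AcOH, EtOH, 70 °C) would give its hydrazone F2.
  - Oxidation with MnO2 (CH2Cl2, 0 °C) would give the diaryldiazomethane F3, which is not isolated.
  - F3 is treated with Rh2(S-PTAD)4, dirhodium tetrakis[N-phthaloyl-(S)-adamantylglycinate], or its enantiomer (1 mol %, CH2Cl2, 0 °C), whichever delivers the (3S) centre.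
  - The donor/donor rhodium carbene should insert enantioselectively into a benzylic C–H bond of the OCH2 group, forming the C2–C3 bond and the cis-(2R,3S)-dihydrobenzofuran silyl ether F4.
  - n-Bu4NF/AcOH would then free the cis-(2R,3S) phenol F5.
  - A catalytic achiral acid (diphenyl phosphate, CH2Cl2, rt) should equilibrate C2 through quinone methide 14, without touching C3, to the trans isomer 15.

**Step 6.**
- What may go wrong: Wurtz homocoupling during formation of the electron-rich benzylic Grignard reagent, incomplete addition to the chelated magnesium phenoxide of the ketone, or loss of the silyl group under the basic conditions.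
- Fallback setting out from ketone 5 and coming back at precursor 13:
  - Wittig methylenation of 5 (Ph3PCH3Br, KOt-Bu, 3 equiv each, THF, 0 °C → rt; the first equivalent of ylide is spent on the phenol) would give 4-bromo-2-[1-(3,5-dimethoxyphenyl)ethenyl]phenol F6.
  - Mizoroki–Heck arylation of its terminal CH2 with 4-iodo-2-methoxyphenol (Pd(OAc)2, n-Bu4NCl, KOAc, DMF, 70 °C) would give 13 directly; the aryl iodide reacts while the ring A bromide should stay intact at this temperature.
  - No silyl group is involved in this path.

**Step 11.**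
- What may go wrong: Lewis acid cleavage of the benzylic C2–O1 bond in competition with O-demethylation, cationic reactions of the electron-rich stilbene with the HBr that is set free, and air oxidation of the catechol during isolation.
- Fallback setting out from bromide 15 and coming back at target 18, with the ether cleavage moved in front of the coupling:
  - BBr3 (CH2Cl2, −78 → 0 °C) on 15 would give 4-[(2S,3S)-5-bromo-3-(3,5-dihydroxyphenyl)-2,3-dihydro-1-benzofuran-2-yl]benzene-1,2-diol F7.
  - Ac2O/pyridine would give its tetraacetate F8, on which the enantiomeric purity and the trans ring can be checked before the coupling.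
  - For the coupling partner, 3,5-dihydroxybenzaldehyde is methylenated (Ph3PCH3Br, KOt-Bu, THF) to 5-ethenylbenzene-1,3-diol F9 and acetylated to 5-ethenyl-1,3-phenylene diacetate F10.
  - Heck coupling of F8 with F10 under the conditions of step 10 would give the hexaacetate of the target F11.
  - K2CO3 in degassed MeOH at 0 °C, then dilute HCl, releases 18.
  - In this order the stilbene never meets a Lewis acid and the last operation is a mild transesterification. The C2–O1 bond still meets BBr3, but on a substrate that has no stilbene.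

## Further compounds

F1 | step 9 | (5-bromo-2-{[4-(tert-butyldimethylsilyloxy)-3-methoxyphenyl]methoxy}phenyl)(3,5-dimethoxyphenyl)methanone | COc1cc(OC)cc(c1)C(=O)c1cc(Br)ccc1OCc1ccc(O[Si](C)(C)C(C)(C)C)c(OC)c1
F2 | step 9 | [(5-bromo-2-{[4-(tert-butyldimethylsilyloxy)-3-methoxyphenyl]methoxy}phenyl)(3,5-dimethoxyphenyl)methylidene]hydrazine | COc1cc(OC)cc(c1)C(=NN)c1cc(Br)ccc1OCc1ccc(O[Si](C)(C)C(C)(C)C)c(OC)c1
F3 | step 9 | 4-bromo-1-{[4-(tert-butyldimethylsilyloxy)-3-methoxyphenyl]methoxy}-2-[diazo(3,5-dimethoxyphenyl)methyl]benzene | COc1cc(OC)cc(c1)C(=[N+]=[N-])c1cc(Br)ccc1OCc1ccc(O[Si](C)(C)C(C)(C)C)c(OC)c1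
F4 | step 9 | tert-butyl{4-[(2R,3S)-5-bromo-3-(3,5-dimethoxyphenyl)-2,3-dihydro-1-benzofuran-2-yl]-2-methoxyphenoxy}dimethylsilane (cis) | Brc1ccc2c(c1)[C@H](c1cc(OC)cc(OC)c1)[C@H](c1ccc(O[Si](C)(C)C(C)(C)C)c(OC)c1)O2
F5 | step 9 | 4-[(2R,3S)-5-bromo-3-(3,5-dimethoxyphenyl)-2,3-dihydro-1-benzofuran-2-yl]-2-methoxyphenol (cis) | Brc1ccc2c(c1)[C@H](c1cc(OC)cc(OC)c1)[C@H](c1ccc(O)c(OC)c1)O2
F6 | step 6 | 4-bromo-2-[1-(3,5-dimethoxyphenyl)ethenyl]phenol | C=C(c1cc(OC)cc(OC)c1)c1cc(Br)ccc1O
F7 | step 11 | 4-[(2S,3S)-5-bromo-3-(3,5-dihydroxyphenyl)-2,3-dihydro-1-benzofuran-2-yl]benzene-1,2-diol | Brc1ccc2c(c1)[C@H](c1cc(O)cc(O)c1)[C@@H](c1ccc(O)c(O)c1)O2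
F8 | step 11 | tetraacetate of F7 | Brc1ccc2c(c1)[C@H](c1cc(OC(C)=O)cc(OC(C)=O)c1)[C@@H](c1ccc(OC(C)=O)c(OC(C)=O)c1)O2
F9 | step 11 | 5-ethenylbenzene-1,3-diol | C=Cc1cc(O)cc(O)c1
F10 | step 11 | 5-ethenyl-1,3-phenylene diacetate | C=Cc1cc(OC(C)=O)cc(OC(C)=O)c1
F11 | step 11 | hexaacetate of 18 | CC(=O)Oc1cc(OC(C)=O)cc(/C=C/c2ccc3c(c2)[C@H](c2cc(OC(C)=O)cc(OC(C)=O)c2)[C@@H](c2ccc(OC(C)=O)c(OC(C)=O)c2)O3)c1
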